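Before any rate constant is fitted, the charges and the readings already bracket what added reagent can give. The questions and the flasks are these.

the same everywhere: starting material 1.5 M; reagent 1.35 M; free catalyst 11 mM
- grey: precatalyst 28 mM; temperature 35 °C; the very flask that is asked about, followed so far
- green: precatalyst 56 mM; temperature 20 °C; run made earlier
- flask: precatalyst 28 mM; temperature 35 °C; time 20 h

| run | time / h | product / % |
|---|---|---|
| grey | 1.50 | 10.1 |
| grey | 2.50 | 18.4 |
| grey | 4.00 | 26.2 |
| grey | 6.00 | 33.5 |
| grey | 8.00 | 37.2 |
| grey | 12.0 | 39.6 |
| grey | 20.0 | 41.3 |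
| green | 1.00 | 0.2 |
| green | 2.00 | 1.5 |
| green | 3.00 | 3.7 |
| green | 5.00 | 8.3 |
| green | 6.00 | 9.9 |
| green | 8.00 | 13.8 |

(standard deviation of a reading: 0.5 percentage points)

- eta: change nothing and wait 20 h more
- alpha: at 20 h take out 90 % of the product then present, then wait 20 h
- zeta: at 20 h add reagent, 50.0 % of the amount charged, then wait 20 h
- gamma: at 20 h add free catalyst, 50.0 % of the amount charged, then wait 20 h
- theta: at 20 h raise the temperature by 15 K, then wait 20 h

- product, in percent of the starting material first charged, at 20 h
- the remedy with the largest gain of product, or "none" below 2 percentage points (eta / alpha / zeta / gamma / theta / none)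
- product present, with what was taken out counted in, in percent of the starting material first charged, after zeta
- product present, with what was taken out counted in, in percent of the starting material first charged, after theta

- product taken out counts as made
- "the catalyst" is free catalyst with its forms; second catalyst is a second catalyst
- additions bring no volume worth counting

The grey run is the asked flask, and its reading at 20.0 h gives 41.3 % for "now". Product rose by 1.7 percentage points over its last 8.00 h, although the reagent charge allows 90.0 %. The readings leave both a reversible limit and a spent feed open, so the reckoning here commits to a reading: the reagent is the limiting reagent, and part of it went another way.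

The carried quantity is then the reagent yield, the product made per reagent charged, and the grey run gives 45.9 %.

On this reading, eta, alpha, gamma and theta add no reagent, so each is expected to stay near 41.3 %, and zeta is the remedy. The bound from above turns every added reagent into product: 86.3 %. The bound from below gives the added reagent the same yield: 61.9 %. That bound is an estimate, and it rests on a judgement: the green run, colder and with more precatalyst, starts slowly with 0.2 % at 1.00 h, and the added reagent is expected to do no worse in a flask already running.

The forecast, saying “I favour an equilibrium-like stall”, gave 41.7 % now, 41.5 % after theta, alpha as best, and 52.5 % after zeta, below the bracket.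

The flask gives 41.4 % now, 41.6 % after theta, zeta as best, and 69.3 % after zeta, inside the bracket, so the added reagent yielded 62.0 %.

    starting material + free catalyst ⇌ free catalyst + open intermediate (K = 0.800, k = 0.00990 L mol⁻¹ s⁻¹, Ea = 60.0 kJ mol⁻¹, ΔH = −21.0 kJ mol⁻¹)
    second catalyst + open intermediate ⇌ catalyst intermediate (K = 0.410 L mol⁻¹, k = 0.0680 L mol⁻¹ s⁻¹, Ea = 47.0 kJ mol⁻¹, ΔH = 41.0 kJ mol⁻¹)
    reagent + catalyst intermediate → second catalyst + product (k = 0.0870 L mol⁻¹ s⁻¹, Ea = 68.0 kJ mol⁻¹)
    2 reagent → homo dimer (k = 4.80 × 10⁻⁵ L mol⁻¹ s⁻¹, Ea = 81.0 kJ mol⁻¹)
    precatalyst ⇌ second catalyst (K = 0.300, k = 2.70 × 10⁻⁴ s⁻¹, Ea = 87.0 kJ mol⁻¹, ΔH = 20.0 kJ mol⁻¹)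
    2 second catalyst ⇌ resting dimer (K = 44.0 L mol⁻¹, k = 0.0940 L mol⁻¹ s⁻¹, Ea = 56.0 kJ mol⁻¹, ΔH = −16.0 kJ mol⁻¹)
    (constants at 35 °C)

At 20.0 h the flask holds 0.17 % of its reagent and 0.363 M of homo dimer, and the reagent yield, read as 45.9 %, is the share of the charge won against that pairing. Reagent went to product 1.15 times as fast as to homo dimer at 2.00 h, with 41.3 % of the reagent present, and 20.5 times as fast at 10.0 h, with 2.93 % present. The neighbouring flask with 0.0044 M of free catalyst keeps 0.20 % of its reagent, and its 34.8 % of product is a reagent yield of 38.6 %.

(Readings and results are simulated on assumed constants; scatter was added.)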